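The disconnection is at C5–C6. C6 is both the carbinol carbon of the butenolide (ring B: O–C6–C7=C11–C12) and the allylic terminus of C4=C5 in the ten-membered carbocycle (ring A). A nickel-catalysed, chromium-mediated coupling of the C5 (E)-iodoalkene with the C6 aldehyde closes ring A and sets C6. The resulting alkoxide sits cis to the C12 methyl ester across C7=C11 and lactonises to ring B in the same flask. The precursor 29 is an acyclic methyl (Z)-4-oxo-2-enoate carrying the C8 methacrylate, the C13 acetate, a C2 silyl ether of fixed configuration and the iodoalkene. It is made from a 2-silylfuran by singlet-oxygen cleavage.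

Key step: step 18

Remark: atoms are labelled C1–C13 as in germacranolides (C1–C10 carbocycle, C11/C12/C13 = lactone α-carbon, carbonyl carbon and acetoxymethyl carbon); because C2 ends as a ketone its configuration is immaterial, and it is set as 2R by catalyst choice only so that every intermediate, including the ring-closure substrate, is a single stereoisomer (the lactol carbon of 28 and the bridgeheads of 26 form as mixtures and carry no descriptor).

Step 1
Reactants: 1 dimethyl furan-3,4-dicarboxylate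
Product: 2 furan-3,4-diyldimethanol
Conditions: LiAlH4, THF, 0 °C → rt
Reagents that add atoms: none
Why: Hydride reduction of both conjugated esters by LiAlH4 gives the symmetric diol without touching the furan ring.

Step 2
Reactants: 2 furan-3,4-diyldimethanol
Product: 3 3,4-bis{[(tert-butyldimethylsilyl)oxy]methyl}furan
Conditions: TBSCl (2.3 equiv), imidazole, DMF, rt
Reagents that add atoms: tert-butyldimethylsilyl chloride, CC(C)(C)[Si](C)(C)Cl
Why: Imidazole-promoted O-silylation of both primary alcohols keeps the molecule symmetric, so the next step can give only one regioisomer.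

Step 3
Reactants: 3 3,4-bis{[(tert-butyldimethylsilyl)oxy]methyl}furan
Product: 6 tert-butyl{4-[(tert-butyldimethylsilyloxy)methyl]-3-[(4-methoxybenzyloxy)methyl]furan-2-yl}dimethylsilane, via 2-lithiofuran 4 (not isolated), via lithium alkoxide 5 (not isolated)
Conditions: n-BuLi (1.1 equiv), HMPA, THF, −78 → 0 °C; then PMBBr, 0 °C → rt
Reagents that add atoms: 4-methoxybenzyl bromide, COc1ccc(CBr)cc1
Why: α-Lithiation of the furan is followed by a 1,4 O→C silyl shift (retro-Brook rearrangement) that puts silicon on the ring carbon destined to become C12 and frees the alkoxide of the neighbouring C13 arm, which is then capped in the same flask by Williamson alkylation.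

Step 4
Reactants: 6 tert-butyl{4-[(tert-butyldimethylsilyloxy)methyl]-3-[(4-methoxybenzyloxy)methyl]furan-2-yl}dimethylsilane
Product: 7 {5-(tert-butyldimethylsilyl)-4-[(4-methoxybenzyloxy)methyl]furan-3-yl}methanol
Conditions: TBAF (1.1 equiv), THF, 0 °C
Reagents that add atoms: none
Why: Fluoride-mediated desilylation cleaves the primary O–Si bond far faster than the furyl C–Si bond, so only the hydroxyl of the future C8 arm is released.

Step 5
Reactants: 7 {5-(tert-butyldimethylsilyl)-4-[(4-methoxybenzyloxy)methyl]furan-3-yl}methanol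
Product: 8 5-(tert-butyldimethylsilyl)-4-[(4-methoxybenzyloxy)methyl]furan-3-carbaldehyde
Conditions: MnO2, CH2Cl2, rt
Reagents that add atoms: none
Why: MnO2 oxidation of the furylic (benzylic-type) primary alcohol stops cleanly at the aldehyde, whose carbon becomes C8.

Step 6
Reactants: 8 5-(tert-butyldimethylsilyl)-4-[(4-methoxybenzyloxy)methyl]furan-3-carbaldehyde; 9 allenylboronic acid pinacol ester
Product: 11 (1S)-1-{5-(tert-butyldimethylsilyl)-4-[(4-methoxybenzyloxy)methyl]furan-3-yl}but-3-yn-1-ol, via pinacol borate 10 (not isolated)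
Conditions: 9 (1.5 equiv), (S)-3,3'-bis(2,4,6-triisopropylphenyl)-1,1'-binaphthyl-2,2'-diyl hydrogen phosphate [(S)-TRIP] (5 mol %), 4 Å MS, toluene, −20 °C → rt; aq. NaHCO3
Reagents that add atoms: 9 allenylboronic acid pinacol ester, C=C=CB1OC(C)(C)C(C)(C)O1
Why: Chiral phosphoric acid-catalysed propargylboration passes through a closed six-membered SE2' transition state in which the (S)-catalyst is expected to expose the Si face of the aldehyde, which sets C8 as S (to be verified by Mosher ester analysis).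

Step 7
Reactants: 11 (1S)-1-{5-(tert-butyldimethylsilyl)-4-[(4-methoxybenzyloxy)methyl]furan-3-yl}but-3-yn-1-ol
Product: 12 tert-butyl{4-[(1S)-1-(4-methoxybenzyloxy)but-3-yn-1-yl]-3-[(4-methoxybenzyloxy)methyl]furan-2-yl}dimethylsilane
Conditions: NaH, PMBBr, tetrabutylammonium iodide (cat.), THF/DMF, 0 °C → rt
Reagents that add atoms: 4-methoxybenzyl bromide, COc1ccc(CBr)cc1
Why: Williamson etherification at oxygen masks the C8 hydroxyl with the same oxidatively removable group as the C13 hydroxyl, so that both can be released together later while C8 is untouched.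

Step 8
Reactants: 12 tert-butyl{4-[(1S)-1-(4-methoxybenzyloxy)but-3-yn-1-yl]-3-[(4-methoxybenzyloxy)methyl]furan-2-yl}dimethylsilane
Product: 15 (2E,5S)-5-{5-(tert-butyldimethylsilyl)-4-[(4-methoxybenzyloxy)methyl]furan-3-yl}-5-(4-methoxybenzyloxy)-3-methylpent-2-en-1-ol, via alkenylalane 13 (not isolated), via lithium alanate 14 (not isolated)
Conditions: Me3Al (3 equiv), Cp2ZrCl2 (0.3 equiv), CH2Cl2, 0 °C → rt; volatiles removed; n-BuLi (1 equiv), hexane/THF, −78 → 0 °C; (CH2O)n, rt
Reagents that add atoms: trimethylaluminium, C[Al](C)C; paraformaldehyde (as formaldehyde), C=O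
Why: Negishi zirconium-catalysed syn-methylalumination places methyl on the internal and aluminium on the terminal alkyne carbon, which fixes the E geometry of C1=C10, and the derived alanate is hydroxymethylated by formaldehyde with retention to bring in C2.

Step 9
Reactants: 15 (2E,5S)-5-{5-(tert-butyldimethylsilyl)-4-[(4-methoxybenzyloxy)methyl]furan-3-yl}-5-(4-methoxybenzyloxy)-3-methylpent-2-en-1-ol
Product: 16 (2E,5S)-5-{5-(tert-butyldimethylsilyl)-4-[(4-methoxybenzyloxy)methyl]furan-3-yl}-5-(4-methoxybenzyloxy)-3-methylpent-2-enal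
Conditions: MnO2, CH2Cl2, rt
Reagents that add atoms: none
Why: MnO2 selectively oxidises the primary allylic alcohol to the conjugated (E)-enal, the C2 aldehyde, without affecting the ethers or the silylfuran.

Step 10
Reactants: 16 (2E,5S)-5-{5-(tert-butyldimethylsilyl)-4-[(4-methoxybenzyloxy)methyl]furan-3-yl}-5-(4-methoxybenzyloxy)-3-methylpent-2-enal; 9 allenylboronic acid pinacol ester
Product: 18 (4R,5E,8S)-8-{5-(tert-butyldimethylsilyl)-4-[(4-methoxybenzyloxy)methyl]furan-3-yl}-8-(4-methoxybenzyloxy)-6-methyloct-5-en-1-yn-4-ol, via pinacol borate 17 (not isolated)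
Conditions: 9 (1.5 equiv), (R)-3,3'-bis(2,4,6-triisopropylphenyl)-1,1'-binaphthyl-2,2'-diyl hydrogen phosphate [(R)-TRIP] (5 mol %), 4 Å MS, toluene, −20 °C → rt; aq. NaHCO3
Reagents that add atoms: 9 allenylboronic acid pinacol ester, C=C=CB1OC(C)(C)C(C)(C)O1
Why: The same phosphoric acid-catalysed propargylboration adds the C3–C5 unit 1,2 to the enal, the (R)-catalyst being expected to direct Re-face attack and give the 2R carbinol, a centre that only has to be uniform because it is oxidised in the last step.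

Step 11
Reactants: 18 (4R,5E,8S)-8-{5-(tert-butyldimethylsilyl)-4-[(4-methoxybenzyloxy)methyl]furan-3-yl}-8-(4-methoxybenzyloxy)-6-methyloct-5-en-1-yn-4-ol
Product: 19 tert-butyl{[(4R,5E,8S)-8-{5-(tert-butyldimethylsilyl)-4-[(4-methoxybenzyloxy)methyl]furan-3-yl}-8-(4-methoxybenzyloxy)-6-methyloct-5-en-1-yn-4-yl]oxy}dimethylsilane
Conditions: TBSCl, imidazole, DMF, rt
Reagents that add atoms: tert-butyldimethylsilyl chloride, CC(C)(C)[Si](C)(C)Cl
Why: Imidazole-promoted silylation protects the secondary allylic alcohol before the Lewis-acidic aluminium reagent of the next step could ionise it.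

Step 12
Reactants: 19 tert-butyl{[(4R,5E,8S)-8-{5-(tert-butyldimethylsilyl)-4-[(4-methoxybenzyloxy)methyl]furan-3-yl}-8-(4-methoxybenzyloxy)-6-methyloct-5-en-1-yn-4-yl]oxy}dimethylsilane
Product: 21 tert-butyl{[(1E,4R,5E,8S)-8-{5-(tert-butyldimethylsilyl)-4-[(4-methoxybenzyloxy)methyl]furan-3-yl}-1-iodo-8-(4-methoxybenzyloxy)-2,6-dimethylocta-1,5-dien-4-yl]oxy}dimethylsilane, via alkenylalane 20 (not isolated)
Conditions: Me3Al (3 equiv), Cp2ZrCl2 (0.3 equiv), CH2Cl2, 0 °C → rt; I2, THF, −30 → 0 °C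
Reagents that add atoms: trimethylaluminium, C[Al](C)C; iodine, II
Why: A second Negishi syn-methylalumination followed by iodinolysis of the C–Al bond with retention gives the (E)-iodoalkene with methyl on C4, ethers and silanes being inert to Me3Al.

Step 13
Reactants: 21 tert-butyl{[(1E,4R,5E,8S)-8-{5-(tert-butyldimethylsilyl)-4-[(4-methoxybenzyloxy)methyl]furan-3-yl}-1-iodo-8-(4-methoxybenzyloxy)-2,6-dimethylocta-1,5-dien-4-yl]oxy}dimethylsilane
Product: 22 (1S,3E,5R,7E)-1-[5-(tert-butyldimethylsilyl)-4-(hydroxymethyl)furan-3-yl]-5-[(tert-butyldimethylsilyl)oxy]-8-iodo-3,7-dimethylocta-3,7-dien-1-ol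
Conditions: DDQ (2.6 equiv), CH2Cl2/pH 7 buffer, 0 °C
Reagents that add atoms: none
Why: Oxidative cleavage of both p-methoxybenzyl ethers by DDQ proceeds by hydride abstraction at the anisyl methylene and hydrolysis of the oxocarbenium ion, while the silyl ether, the silylfuran and the iodoalkene are expected to survive in the buffered two-phase medium.

Step 14
Reactants: 22 (1S,3E,5R,7E)-1-[5-(tert-butyldimethylsilyl)-4-(hydroxymethyl)furan-3-yl]-5-[(tert-butyldimethylsilyl)oxy]-8-iodo-3,7-dimethylocta-3,7-dien-1-ol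
Product: 23 {2-(tert-butyldimethylsilyl)-4-[(1S,3E,5R,7E)-5-[(tert-butyldimethylsilyl)oxy]-1-hydroxy-8-iodo-3,7-dimethylocta-3,7-dien-1-yl]furan-3-yl}methyl acetate
Conditions: AcCl (1.05 equiv), 2,4,6-collidine, CH2Cl2, −78 °C
Reagents that add atoms: acetyl chloride, CC(Cl)=O
Why: Kinetically controlled acylation with a hindered pyridine base acetylates the primary C13 hydroxyl in preference to the more hindered secondary C8 hydroxyl.

Step 15
Reactants: 23 {2-(tert-butyldimethylsilyl)-4-[(1S,3E,5R,7E)-5-[(tert-butyldimethylsilyl)oxy]-1-hydroxy-8-iodo-3,7-dimethylocta-3,7-dien-1-yl]furan-3-yl}methyl acetate; 24 methacryloyl chloride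
Product: 25 (1S,3E,5R,7E)-1-[4-(acetoxymethyl)-5-(tert-butyldimethylsilyl)furan-3-yl]-5-[(tert-butyldimethylsilyl)oxy]-8-iodo-3,7-dimethylocta-3,7-dien-1-yl methacrylate
Conditions: 24 (2 equiv), Et3N, 4-(dimethylamino)pyridine (cat.), CH2Cl2, 0 °C
Reagents that add atoms: 24 methacryloyl chloride, C=C(C)C(Cl)=O
Why: DMAP-catalysed acylation (nucleophilic catalysis) esterifies the remaining secondary alcohol at oxygen, so C8 keeps its S configuration.

Step 16
Reactants: 25 (1S,3E,5R,7E)-1-[4-(acetoxymethyl)-5-(tert-butyldimethylsilyl)furan-3-yl]-5-[(tert-butyldimethylsilyl)oxy]-8-iodo-3,7-dimethylocta-3,7-dien-1-yl methacrylate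
Product: 28 (1S,3E,5R,7E)-1-[4-(acetoxymethyl)-2-hydroxy-5-oxo-2,5-dihydrofuran-3-yl]-5-[(tert-butyldimethylsilyl)oxy]-8-iodo-3,7-dimethylocta-3,7-dien-1-yl methacrylate, via furan endoperoxide 26 (not isolated), via silyl ester 27 (not isolated)
Conditions: O2, hν (>500 nm), 5,10,15,20-tetraphenylporphyrin (cat.), CH2Cl2, −78 °C; then THF/H2O/AcOH, rt
Reagents that add atoms: oxygen, O=O
Why: Singlet oxygen adds [4+2] to the furan far faster than it reacts with the trisubstituted alkenes, and the C→O silyl shift in the 2-silylfuran endoperoxide turns the silylated carbon into the C12 carboxyl and the unsubstituted α-carbon into the aldehyde-level C6, the labile silyl ester being hydrolysed to the pseudo-acid on work-up.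

Step 17
Reactants: 28 (1S,3E,5R,7E)-1-[4-(acetoxymethyl)-2-hydroxy-5-oxo-2,5-dihydrofuran-3-yl]-5-[(tert-butyldimethylsilyl)oxy]-8-iodo-3,7-dimethylocta-3,7-dien-1-yl methacrylate
Product: 29 methyl (2Z,4S,6E,8R,10E)-2-(acetoxymethyl)-8-[(tert-butyldimethylsilyl)oxy]-3-formyl-11-iodo-4-(methacryloyloxy)-6,10-dimethylundeca-2,6,10-trienoate
Conditions: MeI, KHCO3, DMF, 0 °C → rt
Reagents that add atoms: iodomethane, CI
Why: Bicarbonate opens the pseudo-acid to its carboxylate, and SN2 O-alkylation of that carboxylate by iodomethane traps the open-chain tautomer as the (Z)-aldehyde ester without a base strong enough to enolise toward C13.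

Step 18
Reactants: 29 methyl (2Z,4S,6E,8R,10E)-2-(acetoxymethyl)-8-[(tert-butyldimethylsilyl)oxy]-3-formyl-11-iodo-4-(methacryloyloxy)-6,10-dimethylundeca-2,6,10-trienoate
Product: 32 (2R,6R,8S)-13-acetoxy-2-[(tert-butyldimethylsilyl)oxy]-8-(methacryloyloxy)germacra-1(10)E,4E,7(11)-trien-12,6-olide, via alkenylchromium 30 (not isolated), via chromium alkoxide 31 (not isolated)
Conditions: CrCl2 (10 equiv), NiCl2 (0.1 equiv), DMF, rt, slow addition of 29 (final 2 mM); aq. NH4Cl
Reagents that add atoms: none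
Why: Zerovalent nickel, formed from NiCl2 by reduction with CrCl2, inserts into the C5–I bond and hands the alkenyl group to trivalent chromium with retention of the E geometry; the alkenylchromium adds to the C6 aldehyde, and the chromium alkoxide then attacks the C12 methyl ester held cis to it across C7=C11 and expels methoxide. The closest known reaction type is the Nozaki–Hiyama–Kishi macrocyclisation of an iodoalkene onto an aldehyde followed by lactonisation of the alkoxide onto a neighbouring ester. Ring A (the ten-membered carbocycle) closes by 10-exo-trig carbonyl addition under high dilution, and ring B (the butenolide) closes by 5-exo-trig acyl substitution. The new C6 centre is controlled by C8: allylic 1,3-strain with the C13 acetoxymethyl group keeps H8 in the plane of C7=C11, so the C9 tether leaves one face of the enal and the alkenylchromium is expected to reach C6 from the opposite face, the staggered arrangement of the two ring bonds that a ten-membered (E,E)-diene prefers, which gives 6R with the lactone oxygen and the C8 ester oxygen on the same side of ring A. The step needs chemoselectivity for the aldehyde over the methyl ester, acetate, methacrylate and enoate, which the low basicity and strong aldehyde preference of organochromium reagents provide, and it needs ring closure to beat intermolecular coupling, which dilution secures.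

Step 19
Reactants: 32 (2R,6R,8S)-13-acetoxy-2-[(tert-butyldimethylsilyl)oxy]-8-(methacryloyloxy)germacra-1(10)E,4E,7(11)-trien-12,6-olide
Product: 33 (2R,6R,8S)-13-acetoxy-2-hydroxy-8-(methacryloyloxy)germacra-1(10)E,4E,7(11)-trien-12,6-olide
Conditions: HF·pyridine, pyridine, THF, 0 °C → rt
Reagents that add atoms: none
Why: Buffered fluoride-mediated desilylation removes the secondary silyl ether without the basic conditions that would endanger the acetate, the methacrylate and the butenolide γ-hydrogen at C6.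

Step 20
Reactants: 33 (2R,6R,8S)-13-acetoxy-2-hydroxy-8-(methacryloyloxy)germacra-1(10)E,4E,7(11)-trien-12,6-olide
Product: 34 (6R,8S)-13-acetoxy-8-(methacryloyloxy)-2-oxogermacra-1(10)E,4E,7(11)-trien-12,6-olide (CNP0325594.1)
Conditions: Dess–Martin periodinane, CH2Cl2, 0 °C → rt
Reagents that add atoms: none
Why: Dess–Martin oxidation of the allylic alcohol gives the C2 enone under neutral conditions that leave C6, C8 and the skipped C4=C5 alkene untouched.

Compound list

1 | dimethyl furan-3,4-dicarboxylate | COC(=O)c1cocc1C(=O)OC | starting material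
2 | furan-3,4-diyldimethanol | OCc1cocc1CO | intermediate
3 | 3,4-bis{[(tert-butyldimethylsilyl)oxy]methyl}furan | CC(C)(C)[Si](C)(C)OCc1cocc1CO[Si](C)(C)C(C)(C)C | intermediate
4 | 2-lithio-3,4-bis{[(tert-butyldimethylsilyl)oxy]methyl}furan (not isolated) | CC(C)(C)[Si](C)(C)OCc1coc([Li])c1CO[Si](C)(C)C(C)(C)C | intermediate
5 | lithium {2-(tert-butyldimethylsilyl)-4-[(tert-butyldimethylsilyloxy)methyl]furan-3-yl}methanolate (not isolated) | CC(C)(C)[Si](C)(C)OCc1coc([Si](C)(C)C(C)(C)C)c1CO[Li] | intermediate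
6 | tert-butyl{4-[(tert-butyldimethylsilyloxy)methyl]-3-[(4-methoxybenzyloxy)methyl]furan-2-yl}dimethylsilane | CC(C)(C)[Si](C)(C)OCc1coc([Si](C)(C)C(C)(C)C)c1COCc1ccc(OC)cc1 | intermediate
7 | {5-(tert-butyldimethylsilyl)-4-[(4-methoxybenzyloxy)methyl]furan-3-yl}methanol | OCc1coc([Si](C)(C)C(C)(C)C)c1COCc1ccc(OC)cc1 | intermediate
8 | 5-(tert-butyldimethylsilyl)-4-[(4-methoxybenzyloxy)methyl]furan-3-carbaldehyde | O=Cc1coc([Si](C)(C)C(C)(C)C)c1COCc1ccc(OC)cc1 | intermediate
9 | allenylboronic acid pinacol ester | C=C=CB1OC(C)(C)C(C)(C)O1 | starting material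
10 | pinacol borate ester of 11 (O–B bond at C8; not isolated) | C#CC[C@H](OB1OC(C)(C)C(C)(C)O1)c1coc([Si](C)(C)C(C)(C)C)c1COCc1ccc(OC)cc1 | intermediate
11 | (1S)-1-{5-(tert-butyldimethylsilyl)-4-[(4-methoxybenzyloxy)methyl]furan-3-yl}but-3-yn-1-ol | C#CC[C@H](O)c1coc([Si](C)(C)C(C)(C)C)c1COCc1ccc(OC)cc1 | intermediate
12 | tert-butyl{4-[(1S)-1-(4-methoxybenzyloxy)but-3-yn-1-yl]-3-[(4-methoxybenzyloxy)methyl]furan-2-yl}dimethylsilane | C#CC[C@H](OCc1ccc(OC)cc1)c1coc([Si](C)(C)C(C)(C)C)c1COCc1ccc(OC)cc1 | intermediate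
13 | (E)-alkenyldimethylalane from 12 (AlMe2 on C1, methyl on C10; not isolated) | C[Al](C)/C=C(\C)C[C@H](OCc1ccc(OC)cc1)c1coc([Si](C)(C)C(C)(C)C)c1COCc1ccc(OC)cc1 | intermediate
14 | lithium butyl(alkenyl)dimethylaluminate from 13 (not isolated) | [Li+].CCCC[Al-](C)(C)/C=C(\C)C[C@H](OCc1ccc(OC)cc1)c1coc([Si](C)(C)C(C)(C)C)c1COCc1ccc(OC)cc1 | intermediate
15 | (2E,5S)-5-{5-(tert-butyldimethylsilyl)-4-[(4-methoxybenzyloxy)methyl]furan-3-yl}-5-(4-methoxybenzyloxy)-3-methylpent-2-en-1-ol | OC/C=C(\C)C[C@H](OCc1ccc(OC)cc1)c1coc([Si](C)(C)C(C)(C)C)c1COCc1ccc(OC)cc1 | intermediate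
16 | (2E,5S)-5-{5-(tert-butyldimethylsilyl)-4-[(4-methoxybenzyloxy)methyl]furan-3-yl}-5-(4-methoxybenzyloxy)-3-methylpent-2-enal | O=C/C=C(\C)C[C@H](OCc1ccc(OC)cc1)c1coc([Si](C)(C)C(C)(C)C)c1COCc1ccc(OC)cc1 | intermediate
17 | pinacol borate ester of 18 (O–B bond at C2; not isolated) | C#CC[C@@H](OB1OC(C)(C)C(C)(C)O1)/C=C(\C)C[C@H](OCc1ccc(OC)cc1)c1coc([Si](C)(C)C(C)(C)C)c1COCc1ccc(OC)cc1 | intermediate
18 | (4R,5E,8S)-8-{5-(tert-butyldimethylsilyl)-4-[(4-methoxybenzyloxy)methyl]furan-3-yl}-8-(4-methoxybenzyloxy)-6-methyloct-5-en-1-yn-4-ol | C#CC[C@@H](O)/C=C(\C)C[C@H](OCc1ccc(OC)cc1)c1coc([Si](C)(C)C(C)(C)C)c1COCc1ccc(OC)cc1 | intermediate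
19 | tert-butyl{[(4R,5E,8S)-8-{5-(tert-butyldimethylsilyl)-4-[(4-methoxybenzyloxy)methyl]furan-3-yl}-8-(4-methoxybenzyloxy)-6-methyloct-5-en-1-yn-4-yl]oxy}dimethylsilane | C#CC[C@@H](O[Si](C)(C)C(C)(C)C)/C=C(\C)C[C@H](OCc1ccc(OC)cc1)c1coc([Si](C)(C)C(C)(C)C)c1COCc1ccc(OC)cc1 | intermediate
20 | (E)-alkenyldimethylalane from 19 (AlMe2 on C5, methyl on C4; not isolated) | C[Al](C)/C=C(\C)C[C@@H](O[Si](C)(C)C(C)(C)C)/C=C(\C)C[C@H](OCc1ccc(OC)cc1)c1coc([Si](C)(C)C(C)(C)C)c1COCc1ccc(OC)cc1 | intermediate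
21 | tert-butyl{[(1E,4R,5E,8S)-8-{5-(tert-butyldimethylsilyl)-4-[(4-methoxybenzyloxy)methyl]furan-3-yl}-1-iodo-8-(4-methoxybenzyloxy)-2,6-dimethylocta-1,5-dien-4-yl]oxy}dimethylsilane | I/C=C(\C)C[C@@H](O[Si](C)(C)C(C)(C)C)/C=C(\C)C[C@H](OCc1ccc(OC)cc1)c1coc([Si](C)(C)C(C)(C)C)c1COCc1ccc(OC)cc1 | intermediate
22 | (1S,3E,5R,7E)-1-[5-(tert-butyldimethylsilyl)-4-(hydroxymethyl)furan-3-yl]-5-[(tert-butyldimethylsilyl)oxy]-8-iodo-3,7-dimethylocta-3,7-dien-1-ol | I/C=C(\C)C[C@@H](O[Si](C)(C)C(C)(C)C)/C=C(\C)C[C@H](O)c1coc([Si](C)(C)C(C)(C)C)c1CO | intermediate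
23 | {2-(tert-butyldimethylsilyl)-4-[(1S,3E,5R,7E)-5-[(tert-butyldimethylsilyl)oxy]-1-hydroxy-8-iodo-3,7-dimethylocta-3,7-dien-1-yl]furan-3-yl}methyl acetate | I/C=C(\C)C[C@@H](O[Si](C)(C)C(C)(C)C)/C=C(\C)C[C@H](O)c1coc([Si](C)(C)C(C)(C)C)c1COC(C)=O | intermediate
24 | methacryloyl chloride | C=C(C)C(Cl)=O | starting material
25 | (1S,3E,5R,7E)-1-[4-(acetoxymethyl)-5-(tert-butyldimethylsilyl)furan-3-yl]-5-[(tert-butyldimethylsilyl)oxy]-8-iodo-3,7-dimethylocta-3,7-dien-1-yl methacrylate | I/C=C(\C)C[C@@H](O[Si](C)(C)C(C)(C)C)/C=C(\C)C[C@H](OC(=O)C(C)=C)c1coc([Si](C)(C)C(C)(C)C)c1COC(C)=O | intermediate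
26 | 2,3-dioxa-7-oxabicyclo[2.2.1]hept-5-ene endoperoxide of 25 (silicon on a bridgehead, both bridgehead configurations; not isolated) | CC(C)(C)[Si](C)(C)C12OOC(O1)C([C@@H](OC(=O)C(C)=C)C/C(C)=C/[C@H](O[Si](C)(C)C(C)(C)C)C/C(C)=C/I)=C2COC(C)=O | intermediate
27 | tert-butyldimethylsilyl (2Z,4S,6E,8R,10E)-2-(acetoxymethyl)-8-[(tert-butyldimethylsilyl)oxy]-3-formyl-11-iodo-4-(methacryloyloxy)-6,10-dimethylundeca-2,6,10-trienoate (not isolated) | C=C(C)C(=O)O[C@@H](C/C(C)=C/[C@H](O[Si](C)(C)C(C)(C)C)C/C(C)=C/I)/C(C=O)=C(\COC(C)=O)C(=O)O[Si](C)(C)C(C)(C)C | intermediate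
28 | (1S,3E,5R,7E)-1-[4-(acetoxymethyl)-2-hydroxy-5-oxo-2,5-dihydrofuran-3-yl]-5-[(tert-butyldimethylsilyl)oxy]-8-iodo-3,7-dimethylocta-3,7-dien-1-yl methacrylate (lactol carbon as equilibrating epimers) | C=C(C)C(=O)O[C@@H](C/C(C)=C/[C@H](O[Si](C)(C)C(C)(C)C)C/C(C)=C/I)C1=C(COC(C)=O)C(=O)OC1O | intermediate
29 | methyl (2Z,4S,6E,8R,10E)-2-(acetoxymethyl)-8-[(tert-butyldimethylsilyl)oxy]-3-formyl-11-iodo-4-(methacryloyloxy)-6,10-dimethylundeca-2,6,10-trienoate | C=C(C)C(=O)O[C@@H](C/C(C)=C/[C@H](O[Si](C)(C)C(C)(C)C)C/C(C)=C/I)/C(C=O)=C(\COC(C)=O)C(=O)OC | intermediate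
30 | alkenylchromium dichloride from 29 (CrCl2 in place of iodine on C5; not isolated) | C=C(C)C(=O)O[C@@H](C/C(C)=C/[C@H](O[Si](C)(C)C(C)(C)C)C/C(C)=C/[Cr](Cl)Cl)/C(C=O)=C(\COC(C)=O)C(=O)OC | intermediate
31 | dichlorochromium (6R)-alkoxide of the ring-closed ten-membered hydroxy methyl ester (not isolated) | C=C(C)C(=O)O[C@H]1C/C(C)=C/[C@H](O[Si](C)(C)C(C)(C)C)C/C(C)=C/[C@@H](O[Cr](Cl)Cl)/C1=C(/COC(C)=O)C(=O)OC | intermediate
32 | (2R,6R,8S)-13-acetoxy-2-[(tert-butyldimethylsilyl)oxy]-8-(methacryloyloxy)germacra-1(10)E,4E,7(11)-trien-12,6-olide | C=C(C)C(=O)O[C@H]1C/C(C)=C/[C@H](O[Si](C)(C)C(C)(C)C)C/C(C)=C/[C@H]2OC(=O)C(COC(C)=O)=C12 | intermediate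
33 | (2R,6R,8S)-13-acetoxy-2-hydroxy-8-(methacryloyloxy)germacra-1(10)E,4E,7(11)-trien-12,6-olide | C=C(C)C(=O)O[C@H]1C/C(C)=C/[C@H](O)C/C(C)=C/[C@H]2OC(=O)C(COC(C)=O)=C12 | intermediate
34 | (6R,8S)-13-acetoxy-8-(methacryloyloxy)-2-oxogermacra-1(10)E,4E,7(11)-trien-12,6-olide (CNP0325594.1) | C=C(C)C(=O)O[C@H]1C/C(C)=C/C(=O)C/C(C)=C/[C@H]2OC(=O)C(COC(C)=O)=C12 | target

Total step count: 20. Longest linear sequence: 20 steps (1 → 34); 9 and 24 are purchased.

Steps most likely to fail

Step 18 (ring closure). The alkenylchromium may be delivered to the wrong face of the C6 aldehyde, or single-electron reduction of the electron-poor oxo-enoate by CrCl2 may compete with the coupling. The fallback corrects C6 after ring closure. It sets out from 28, whose carboxyl group is alkylated with O-tert-butyl-N,N'-diisopropylisourea (CH2Cl2, rt) to give the tert-butyl ester aldehyde F1; the bulky ester is meant to hold back lactonisation. The same nickel/chromium ring closure, through the alkenylchromium species F2 (not isolated), should then stop at the macrocyclic C6 carbinols F3 as an epimer mixture. Dess–Martin oxidation converges both epimers on the cross-conjugated C6 ketone F4. Reduction with catecholborane and (S)-1-methyl-3,3-diphenyltetrahydro-1H,3H-pyrrolo[1,2-c][1,3,2]oxazaborole is expected to give the 6R alcohol F5 under reagent control, the tetrasubstituted enoate arm acting as the large group. Warming F5 with pyridinium p-toluenesulfonate in toluene closes the butenolide and returns the sequence to 32.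

Step 17 (opening and methylation of the pseudo-acid). Alkylation may occur on the lactol oxygen of the ring tautomer, giving a cyclic pseudo-ester with no free aldehyde, or the base may start elimination of the C13 acetate. The fallback avoids alkylation altogether. It sets out from 25: the photooxygenation of step 16 is run without the aqueous hydrolysis, the solvent is exchanged under anhydrous conditions, and the silyl ester 27 is carried straight into the nickel/chromium ring closure. Oxidative addition and transmetallation give the alkenylchromium species F6 (not isolated), and ring closure gives the chromium alkoxide F7 (not isolated). This lactonises by displacing silanolate from the cis silyl ester, so the sequence rejoins the route at 32.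

Step 8 (methylalumination and hydroxymethylation). The aluminate may form incompletely or be captured too slowly by depolymerising paraformaldehyde, so that protonolysis of the C–Al bond gives the 1,1-disubstituted alkene instead of the allylic alcohol. The fallback sets out from 12: the methylalumination is run as before and the alkenylalane 13 is quenched with iodine to give the (E)-iodoalkene F8. Iodine–lithium exchange with t-BuLi (2 equiv, Et2O, −78 °C) gives the alkenyllithium F9 (not isolated), and formylation with DMF returns the sequence to enal 16, bypassing 15.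

Further compounds

F1 | step 18 | tert-butyl (2Z,4S,6E,8R,10E)-2-(acetoxymethyl)-8-[(tert-butyldimethylsilyl)oxy]-3-formyl-11-iodo-4-(methacryloyloxy)-6,10-dimethylundeca-2,6,10-trienoate | C=C(C)C(=O)O[C@@H](C/C(C)=C/[C@H](O[Si](C)(C)C(C)(C)C)C/C(C)=C/I)/C(C=O)=C(\COC(C)=O)C(=O)OC(C)(C)C
F2 | step 18 | alkenylchromium dichloride from F1 (CrCl2 in place of iodine on C5; not isolated) | C=C(C)C(=O)O[C@@H](C/C(C)=C/[C@H](O[Si](C)(C)C(C)(C)C)C/C(C)=C/[Cr](Cl)Cl)/C(C=O)=C(\COC(C)=O)C(=O)OC(C)(C)C
F3 | step 18 | ring-closed ten-membered C6 carbinol with intact tert-butyl ester on C11 (C6 epimers; 2R,8S) | C=C(C)C(=O)O[C@H]1C/C(C)=C/[C@H](O[Si](C)(C)C(C)(C)C)C/C(C)=C/C(O)/C1=C(/COC(C)=O)C(=O)OC(C)(C)C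
F4 | step 18 | ring-closed ten-membered C6 ketone with intact tert-butyl ester (2R,8S) | C=C(C)C(=O)O[C@H]1C/C(C)=C/[C@H](O[Si](C)(C)C(C)(C)C)C/C(C)=C/C(=O)/C1=C(/COC(C)=O)C(=O)OC(C)(C)C
F5 | step 18 | ring-closed ten-membered (6R)-carbinol with intact tert-butyl ester (2R,6R,8S) | C=C(C)C(=O)O[C@H]1C/C(C)=C/[C@H](O[Si](C)(C)C(C)(C)C)C/C(C)=C/[C@@H](O)/C1=C(/COC(C)=O)C(=O)OC(C)(C)C
F6 | step 17 | alkenylchromium dichloride from 27 (CrCl2 in place of iodine on C5; not isolated) | C=C(C)C(=O)O[C@@H](C/C(C)=C/[C@H](O[Si](C)(C)C(C)(C)C)C/C(C)=C/[Cr](Cl)Cl)/C(C=O)=C(\COC(C)=O)C(=O)O[Si](C)(C)C(C)(C)C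
F7 | step 17 | dichlorochromium (6R)-alkoxide of the ring-closed ten-membered hydroxy silyl ester (not isolated) | C=C(C)C(=O)O[C@H]1C/C(C)=C/[C@H](O[Si](C)(C)C(C)(C)C)C/C(C)=C/[C@@H](O[Cr](Cl)Cl)/C1=C(/COC(C)=O)C(=O)O[Si](C)(C)C(C)(C)C
F8 | step 8 | tert-butyl{4-[(1S,3E)-4-iodo-1-(4-methoxybenzyloxy)-3-methylbut-3-en-1-yl]-3-[(4-methoxybenzyloxy)methyl]furan-2-yl}dimethylsilane | I/C=C(\C)C[C@H](OCc1ccc(OC)cc1)c1coc([Si](C)(C)C(C)(C)C)c1COCc1ccc(OC)cc1
F9 | step 8 | (E)-alkenyllithium from F8 (lithium in place of iodine; not isolated) | [Li]/C=C(\C)C[C@H](OCc1ccc(OC)cc1)c1coc([Si](C)(C)C(C)(C)C)c1COCc1ccc(OC)cc1
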